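**Retrosynthetic overview**

1. Target 23 ⇐ lactone acid 21: the 19,20-lactone is opened and C20 is oxidised from alcohol to aldehyde last; 21 ⇐ bis-acetal 20 by one oxidation.
2. Rings C and D of 20 ⇐ vinyl carbinol 18: a C8 cation equivalent is attacked by the C12 vinyl group, and the resulting C13 cation triggers a 1,2-shift of C16 that ends as the C12 ketone (the kaurene-synthase closure and shift, ketone-terminated).
3. 18 ⇐ arene 13 (Birch reduction, methylenation, vinyl addition); the five-membered ring B of 13 ⇐ Δ6 tricycle 12 by oxidative 1,2-shift of C8 from C7 to C6, with C7 extruded at the aldehyde level (the biosynthetic ring contraction, run while C7 is still benzylic).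
4. Rings A and B of 12 ⇐ acyclic aldehyde 7 by one enantioselective radical-cation polyene cyclisation onto an anisole; 7 ⇐ 1 + 2 + 4.
5. Ring order: A and six-membered B together → B contracted to five → C and D together.

Assumption: the target is made as the open 20-aldehyde/19-acid form drawn; C19 in 10–20 (acetal), C16 in 15 and the alkene in 5–7 (drawn E) are carried as mixtures because each is erased later.

Atom labels are the ent-gibberellane numbers of the target throughout (C7 on C6, C18/C19 on C4, C20 on C10; ring B = C5, C6, C8, C9, C10 after contraction). α is the face of C20, β the face of H-5 and H-9. The catalyst in step 5 is used as the enantiomer that gives H-5 β/C20 α; both enantiomers are available.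

**Step 1**
Reactants: 1 triethyl phosphonoacetate; 2 5-bromopentanenitrile
Product: 3 ethyl 6-cyano-2-(diethoxyphosphoryl)hexanoate
Conditions: NaH, DMF, 0 → 50 °C (1 in 1.5-fold excess)
Reagents that add atoms: none
Why: SN2 C-alkylation of the stabilised phosphonoacetate anion installs the C1–C4/C19 chain (nitrile = C19); no stereocentre.

**Step 2**
Reactants: 3 ethyl 6-cyano-2-(diethoxyphosphoryl)hexanoate; 4 3-(4-methoxyphenyl)propanal
Product: 5 ethyl (2E)-2-(4-cyanobutyl)-5-(4-methoxyphenyl)pent-2-enoate
Conditions: NaH, THF, 0 → 23 °C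
Reagents that add atoms: none
Why: Horner–Wadsworth–Emmons olefination builds the trisubstituted C5=C10 alkene (E major); the Z isomer is carried along because alkene geometry is lost in the stepwise radical cyclisation of step 5.

**Step 3**
Reactants: 5 ethyl (2E)-2-(4-cyanobutyl)-5-(4-methoxyphenyl)pent-2-enoate
Product: 6 (6E)-6-(hydroxymethyl)-9-(4-methoxyphenyl)non-6-enal
Conditions: i-Bu2AlH (4.5 equiv), CH2Cl2, −78 → 0 °C; aq. potassium sodium tartrate, then 1 M HCl
Reagents that add atoms: water, O
Why: hydride reduction takes the conjugated ester to the allylic alcohol (C20) and stops at the aldimine for the nitrile, which hydrolyses to the C19 aldehyde on work-up; no stereocentre.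

**Step 4**
Reactants: 6 (6E)-6-(hydroxymethyl)-9-(4-methoxyphenyl)non-6-enal
Product: 7 (6E)-9-(4-methoxyphenyl)-6-[(triisopropylsilyloxy)methyl]non-6-enal
Conditions: i-Pr3SiCl, imidazole, DMF, 23 °C
Reagents that add atoms: chlorotriisopropylsilane, CC(C)[Si](Cl)(C(C)C)C(C)C
Why: O-silylation of the primary allylic alcohol; the TIPS ether is chosen to survive CF3CO2H in step 5 and KOt-Bu in step 6.

**Step 5**
Reactants: 7 (6E)-9-(4-methoxyphenyl)-6-[(triisopropylsilyloxy)methyl]non-6-enal
Product: 8 tricyclic aldehyde (rings A/B trans-fused; C4: H α, CHO β equatorial; H-5 β; C10: CH2OTIPS α; 12-methoxy arene)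
Conditions: 2-tert-butyl-3-methyl-5-(naphthalen-1-ylmethyl)imidazolidin-4-one·CF3CO2H (30 mol %), Cu(OTf)2 (2.5 equiv), NaO2CCF3, CF3CO2H, i-PrCN/DME, 23 °C
Reagents that add atoms: none
Why: organo-SOMO enamine radical-cation polyene cyclisation (the radical counterpart of the cyclase cascade, chosen because a C10 cation next to CH2OSi would suffer a hydride shift): the C4 radical closes ring A 6-endo on C5, the tertiary C10 radical closes ring B on the arene ortho carbon, Cu(OTf)2 re-aromatises, chair-like closures give the trans fusion and the chiral amine sets the absolute configuration.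

**Step 6**
Reactants: 8 tricyclic aldehyde
Product: 9 C4-methylated aldehyde (C18 methyl β; C19 formyl α axial, cis to the C20 CH2OTIPS group)
Conditions: KOt-Bu, MeI, THF, −78 → 0 °C
Reagents that add atoms: iodomethane, CI
Why: aldehyde enolate C-methylation; MeI approaches the exocyclic enolate from the equatorial β face, away from the axial C10 substituent, so the formyl group ends axial and cis to C20.

**Step 7**
Reactants: 9 C4-methylated aldehyde
Product: 11 cyclic methyl acetal (C19H(OMe)–O–C20H2 bridge on the α face of the tricyclic anisole), via lactol 10 (not isolated)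
Conditions: HCl (0.2 equiv, 1.25 M in MeOH), MeOH, 40 °C
Reagents that add atoms: methanol, CO
Why: acid methanolysis removes the silyl group, the freed C20 alcohol closes on the cis-diaxial C19 aldehyde and the lactol is acetalised, so C19 and C20 travel as one inert cyclic acetal.

**Step 8**
Reactants: 11 cyclic methyl acetal
Product: 12 Δ6 cyclic acetal (C6=C7 conjugated with the arene)
Conditions: DDQ (1.2 equiv), 1,4-dioxane, 80 °C
Reagents that add atoms: none
Why: benzylic dehydrogenation (hydride abstraction at C7, para to the methoxy group, then loss of H-6); existing stereocentres are untouched.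

**Step 9**
Reactants: 12 Δ6 cyclic acetal
Product: 13 ring-contracted bis-acetal (five-membered ring B; C6: CH(OMe)2 β, H α)
Conditions: PhI(OH)OTs (1.1 equiv), MeOH, 0 → 23 °C
Reagents that add atoms: methanol, CO
Why: trivalent-iodine oxidative ring contraction of a 1,2-dihydronaphthalene, the same bond reorganisation as the enzymatic ring-B contraction: iodine adds to C6 equatorially on the β face (away from the axial C19/C20 bridge), the antiperiplanar aryl carbon C8 displaces it with inversion and methanol traps the C7 oxocarbenium ion, which leaves C7 β and H-6 α as in the target.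

**Step 10**
Reactants: 13 ring-contracted bis-acetal
Product: 14 dienol ether (ring C: C12(OMe)=C16 and C8=C9, C11 and C15 sp3)
Conditions: Li, NH3(l), THF, t-BuOH, −78 → −33 °C; NH4Cl
Reagents that add atoms: none
Why: Birch reduction of the 1,2-dialkyl-4-methoxybenzene gives the 1-methoxycyclohexa-1,4-diene with the tetrasubstituted C8=C9 bond and a regiodefined enol ether; both acetals are inert.

**Step 11**
Reactants: 14 dienol ether
Product: 16 methylene enone (C12=O, C16=C17H2, C8=C9), via Mannich base 15 (not isolated)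
Conditions: CH2=NMe2+ I−, CH2Cl2, 0 → 23 °C; then MeI; then aq. NaHCO3, 0 °C; used crude
Reagents that add atoms: N,N-dimethylmethyleneiminium iodide, C=[N+](C)C.[I-]
Why: Mannich reaction of the enol ether at C16 (iodide demethylates the oxocarbenium ion to the C12 ketone), then N-quaternisation and E1cB elimination give the α-methylene ketone with C17 in place.

**Step 12**
Reactants: 16 methylene enone
Product: 18 vinyl carbinol TMS ether (C12: vinyl α, OSiMe3 β), via magnesium alkoxide 17 (not isolated)
Conditions: CH2=CHMgBr, CeCl3, THF, −78 °C; then Me3SiCl, Et3N, DMAP (cat.), −78 → 0 °C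
Reagents that add atoms: vinylmagnesium bromide, C=C[Mg]Br; chlorotrimethylsilane, C[Si](C)(C)Cl
Why: 1,2-addition of the vinylcerium reagent (no enolisation, no conjugate addition) to the flat ring-C ketone from the α face, opposite the β-oriented C6 dimethoxymethyl group and C1 methylene, puts C13=C14 on the α face; the alkoxide is silylated in the same flask.

**Step 13**
Reactants: 18 vinyl carbinol TMS ether
Product: 19 9β-phenylselanyl tetracyclic ketone (bicyclo[3.2.1]octan-12-one with the 16-methylene group)
Conditions: PhSeCl + AgOTf (premixed), 2,6-di-tert-butyl-4-methylpyridine, CH2Cl2, −78 → −20 °C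
Reagents that add atoms: benzeneselenenyl chloride, Cl[Se]c1ccccc1
Why: Proposed new method: a selenium-triggered Prins–pinacol cascade modelled on ent-kaurene synthase, in which reversible seleniranium formation on the β face of C8=C9 gives a C8 cation equivalent, the α vinyl group on C12 attacks C8 anti to selenium across the ring to give a secondary C13 cation in a bicyclo[2.2.2]octane, and the alkenyl carbon C16 (better migrating group than C11) shifts from C12 to C13 while the silyloxy group collapses to the ketone, so that C8, C9, C13, the ketone and the exocyclic alkene are set together; the closest known reactions are PhSe+-initiated cation–olefin carbocyclisations and Overman-type Prins–pinacol ring expansions of allylic silyl ethers.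

**Step 14**
Reactants: 19 9β-phenylselanyl tetracyclic ketone
Product: 20 tetracyclic ketone bis-acetal (H-9 β)
Conditions: Bu3SnH, AIBN (cat.), toluene, 80 °C
Reagents that add atoms: none
Why: radical deselenation; the tertiary C9 radical can take hydrogen only on the β face because rings B and C must remain cis-fused on the α face.

**Step 15**
Reactants: 20 tetracyclic ketone bis-acetal
Product: 21 lactone acid (7-carboxylic acid, 19,20-δ-lactone)
Conditions: CrO3, H2SO4, acetone/H2O, 0 °C
Reagents that add atoms: water, O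
Why: Jones oxidation: the aqueous acid hydrolyses both acetals and CrO3 oxidises the C7 aldehyde to the acid and the 19,20-lactol to the lactone; C6 keeps the thermodynamically preferred β-carboxyl configuration and the β,γ-enone cannot conjugate (bridgehead).

**Step 16**
Reactants: 21 lactone acid
Product: 23 ent-12,20-dioxogibberell-16-ene-7,19-dioic acid (target), via hydroxy dicarboxylate 22 (not isolated)
Conditions: n-Bu4NOH (2.2 equiv, aq.), THF, 50 °C; dry by toluene azeotrope; n-Pr4N[RuO4] (5 mol %), NMO, 4 Å MS, MeCN, 23 °C; then 1 M HCl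
Reagents that add atoms: tetrabutylammonium hydroxide, CCCC[N+](CCCC)(CCCC)CCCC.[OH-]
Why: saponification frees the C20 alcohol while C19 stays a carboxylate, and anhydrous Ley–Griffith oxidation stops at the neopentyl aldehyde (the biosynthetic order at C20: alcohol/lactone, then aldehyde); no stereocentre is touched.

**Compound list**

1 | triethyl phosphonoacetate | CCOC(=O)CP(=O)(OCC)OCC | starting material
2 | 5-bromopentanenitrile | N#CCCCCBr | starting material
3 | ethyl 6-cyano-2-(diethoxyphosphoryl)hexanoate | CCOC(=O)C(CCCCC#N)P(=O)(OCC)OCC | intermediate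
4 | 3-(4-methoxyphenyl)propanal | COc1ccc(CCC=O)cc1 | starting material
5 | ethyl (2E)-2-(4-cyanobutyl)-5-(4-methoxyphenyl)pent-2-enoate | CCOC(=O)/C(CCCCC#N)=C/CCc1ccc(OC)cc1 | intermediate
6 | (6E)-6-(hydroxymethyl)-9-(4-methoxyphenyl)non-6-enal | OC/C(CCCCC=O)=C/CCc1ccc(OC)cc1 | intermediate
7 | (6E)-9-(4-methoxyphenyl)-6-[(triisopropylsilyloxy)methyl]non-6-enal | CC(C)[Si](OC/C(CCCCC=O)=C/CCc1ccc(OC)cc1)(C(C)C)C(C)C | intermediate
8 | 12-methoxy-20-(triisopropylsilyloxy)-ent-podocarpa-8,11,13-triene lacking the C4 methyl; C4: H α, CHO β; H-5 β; C20 α | COc1ccc2c(c1)[C@]1(CO[Si](C(C)C)(C(C)C)C(C)C)CCC[C@H](C=O)[C@H]1CC2 | intermediate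
9 | 12-methoxy-20-(triisopropylsilyloxy)-ent-podocarpa-8,11,13-trien-19-al (C18 β, C19 formyl α) | COc1ccc2c(c1)[C@]1(CO[Si](C(C)C)(C(C)C)C(C)C)CCC[C@@](C)(C=O)[C@H]1CC2 | intermediate
10 | 19,20-lactol of 9 after desilylation (19-hydroxy-19,20-epoxide) | COc1ccc2c(c1)[C@@]13COC(O)[C@](C)(CCC3)[C@H]1CC2 | intermediate
11 | 12,19-dimethoxy-19,20-epoxy-ent-podocarpa-8,11,13-triene (cyclic methyl acetal, C19 anomers) | COc1ccc2c(c1)[C@@]13COC(OC)[C@](C)(CCC3)[C@H]1CC2 | intermediate
12 | 12,19-dimethoxy-19,20-epoxy-ent-podocarpa-6,8,11,13-tetraene | COc1ccc2c(c1)[C@@]13COC(OC)[C@](C)(CCC3)[C@H]1C=C2 | intermediate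
13 | ring-B-contracted arene: C6 bears CH(OMe)2 (C7, β) and H (α); 12-methoxy arene; 19,20-cyclic methyl acetal | COc1ccc2c(c1)[C@@]13COC(OC)[C@](C)(CCC3)[C@H]1[C@@H]2C(OC)OC | intermediate
14 | Birch product of 13: ring C is a 1-methoxycyclohexa-1,4-diene (C12(OMe)=C16, C8=C9) | COC1=CCC2=C(C1)[C@@]13COC(OC)[C@](C)(CCC3)[C@H]1[C@@H]2C(OC)OC | intermediate
15 | Mannich base: C12 ketone, C16–CH2NMe2 (C16 epimers), C8=C9 | CN(C)CC1CC2=C(CC1=O)[C@@]13COC(OC)[C@](C)(CCC3)[C@H]1[C@@H]2C(OC)OC | intermediate
16 | methylene enone: C12=O, C16=C17H2, C8=C9 | C=C1CC2=C(CC1=O)[C@@]13COC(OC)[C@](C)(CCC3)[C@H]1[C@@H]2C(OC)OC | intermediate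
17 | bromomagnesium alkoxide of the C12 vinyl carbinol (vinyl α) | C=C1CC2=C(C[C@@]1(C=C)[O-])[C@@]13COC(OC)[C@](C)(CCC3)[C@H]1[C@@H]2C(OC)OC.[Mg+2].[Br-] | intermediate
18 | C12 vinyl carbinol trimethylsilyl ether (vinyl α, OSiMe3 β) | C=C1CC2=C(C[C@@]1(C=C)O[Si](C)(C)C)[C@@]13COC(OC)[C@](C)(CCC3)[C@H]1[C@@H]2C(OC)OC | intermediate
19 | 7,7,19-trimethoxy-9β-(phenylselanyl)-19,20-epoxy-ent-gibberell-16-en-12-one | C=C1C[C@]23C[C@H]1C(=O)C[C@@]2([Se]c1ccccc1)[C@@]14COC(OC)[C@](C)(CCC4)[C@H]1[C@@H]3C(OC)OC | intermediate
20 | 7,7,19-trimethoxy-19,20-epoxy-ent-gibberell-16-en-12-one (H-9 β) | C=C1C[C@]23C[C@H]1C(=O)C[C@H]2[C@@]14COC(OC)[C@](C)(CCC4)[C@H]1[C@@H]3C(OC)OC | intermediate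
21 | 12-oxo-ent-gibberell-16-ene-7,19-dioic acid 19,20-lactone | C=C1C[C@]23C[C@H]1C(=O)C[C@H]2[C@@]14COC(=O)[C@](C)(CCC4)[C@H]1[C@@H]3C(=O)O | intermediate
22 | bis(tetrabutylammonium) 20-hydroxy-12-oxo-ent-gibberell-16-ene-7,19-dioate | C=C1C[C@]23C[C@H]1C(=O)C[C@H]2[C@]1(CO)CCC[C@@](C)(C(=O)[O-])[C@H]1[C@@H]3C(=O)[O-].CCCC[N+](CCCC)(CCCC)CCCC.CCCC[N+](CCCC)(CCCC)CCCC | intermediate
23 | ent-12,20-dioxogibberell-16-ene-7,19-dioic acid (CNP0412196.1) | C=C1C[C@]23C[C@H]1C(=O)C[C@H]2[C@]1(C=O)CCC[C@@](C)(C(=O)O)[C@H]1[C@@H]3C(=O)O | target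

**Totals and risks**

Total step count: 16. Longest linear sequence: 16 steps (1/2 → 23; 4 enters at step 2).

Three steps most likely to fail:

Step 13 (selenium-triggered Prins–pinacol cascade). Seleniranium formation may give allylic selenides or ethers instead, and C11 could migrate in place of C16. The fallback sets out from 18 and comes back at 20, with an epoxide as the cation source. Dimethyldioxirane (acetone, −40 °C) epoxidises the tetrasubstituted C8=C9 bond first and gives the 8,9-epoxide F1 (either face serves). BF3·OEt2 (CH2Cl2, −78 °C) opens it to the tertiary C8 cation, which enters the same vinyl attack and 1,2-shift and gives the 9β-hydroxy ketone F2. This β-hydroxy ketone is dehydrated (Burgess reagent, benzene, 50 °C) to the Δ9(11)-12-enone F3. Conjugate reduction with Li/NH3 (t-BuOH 1 equiv, −78 °C) delivers H-9 on the only accessible β face and returns 20.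

Step 12 (vinyl addition). The facial bias at C12 is small and may favour the wrong epimer. The fallback sets out from 16 and comes back at 18; it inverts C12 by putting the oxygen on last. The same addition without silylation gives the 12-epi carbinol F4 (vinyl β). PhSCl/Et3N (−78 → 0 °C) forms the sulfenate, which rearranges [2,3] to the primary allylic sulfoxide F5 (C12=C13, C14–S(O)Ph). P(OMe)3 in MeOH (50 °C) intercepts the re-formed sulfenate; oxygen is now delivered to the face the carbon nucleophile had preferred, giving the carbinol F6 (vinyl α, OH β). Me3SiCl/imidazole then gives 18.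

Step 11 (methylene enone 16). This is a non-aromatic tautomer of an o-cresol and may aromatise or polymerise. The fallback sets out from 14 and comes back at 18; it postpones the methylene group until C12 is quaternary. The Mannich base 15 is isolated and treated with CH2=CHMgBr/CeCl3 to give the amino alcohol F7, which is silylated (Me3SiOTf, 2,6-lutidine) to the silyl ether F8. N-oxidation (m-CPBA, 1.0 equiv, −78 °C) gives the amine oxide F9, and Cope elimination (THF, 50 °C) gives 18. If C12 emerges with the wrong configuration here, the step-12 fallback applies.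

**Further compounds**

F1 | step 13 | 8,9-epoxide of 18 (epoxide face not fixed) | C=C1CC23OC2(C[C@@]1(C=C)O[Si](C)(C)C)[C@@]14COC(OC)[C@](C)(CCC4)[C@H]1[C@@H]3C(OC)OC
F2 | step 13 | 9β-hydroxy-7,7,19-trimethoxy-19,20-epoxy-ent-gibberell-16-en-12-one | C=C1C[C@]23C[C@H]1C(=O)C[C@@]2(O)[C@@]14COC(OC)[C@](C)(CCC4)[C@H]1[C@@H]3C(OC)OC
F3 | step 13 | 7,7,19-trimethoxy-19,20-epoxy-ent-gibberella-9(11),16-dien-12-one | C=C1C[C@]23C[C@H]1C(=O)C=C2[C@@]14COC(OC)[C@](C)(CCC4)[C@H]1[C@@H]3C(OC)OC
F4 | step 12 | 12-epi vinyl carbinol (vinyl β, OH α) | C=C1CC2=C(C[C@]1(C=C)O)[C@@]13COC(OC)[C@](C)(CCC3)[C@H]1[C@@H]2C(OC)OC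
F5 | step 12 | allylic sulfoxide (C12=C13 exocyclic, C14–S(O)Ph; alkene and sulfur configuration not fixed) | C=C1CC2=C(CC1=CCS(=O)c1ccccc1)[C@@]13COC(OC)[C@](C)(CCC3)[C@H]1[C@@H]2C(OC)OC
F6 | step 12 | vinyl carbinol (vinyl α, OH β) | C=C1CC2=C(C[C@@]1(C=C)O)[C@@]13COC(OC)[C@](C)(CCC3)[C@H]1[C@@H]2C(OC)OC
F7 | step 11 | amino alcohol (C12 vinyl carbinol with C16–CH2NMe2) | CN(C)CC1CC2=C(C[C@@]1(C=C)O)[C@@]13COC(OC)[C@](C)(CCC3)[C@H]1[C@@H]2C(OC)OC
F8 | step 11 | trimethylsilyl ether of F7 | CN(C)CC1CC2=C(C[C@@]1(C=C)O[Si](C)(C)C)[C@@]13COC(OC)[C@](C)(CCC3)[C@H]1[C@@H]2C(OC)OC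
F9 | step 11 | amine N-oxide of F8 | C[N+](C)([O-])CC1CC2=C(C[C@@]1(C=C)O[Si](C)(C)C)[C@@]13COC(OC)[C@](C)(CCC3)[C@H]1[C@@H]2C(OC)OC
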